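The route cuts C4–C5, the bond between the methylidene-bearing carbon and the carbinol carbon of the nine-membered oxacycle (ring O, C3–C10). The last step is a Nozaki–Hiyama–Kishi closure of bromo aldehyde 24. It exploits the 2-substituted allylic alcohol C15H2=C4–C5H(OH) between furanone C3 and lactone C6. In one protecting-group-free operation it closes the final ring, sets C5 and gives the target. Precursor 24 already holds both five-membered rings: the furanone with a 1-bromovinyl group, and the cis-substituted α-methylene lactone with the C5 aldehyde. The H6/H7-cis relation comes from a temporary six-membered lactone allylsilane that is attacked trans to its silyloxy group and then translactonised.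

Key step: step 16

Remark on atom labels (germacrane numbering):
- C1 is the furanone C=O, and C2=C3 is the furanone alkene (C3 bears the ring O).
- C4 carries =C15H2, C5 is the carbinol, C6 is the lactone O–CH, then C7.
- C8 is the ester carbinol, C9 is CH2, and C10 is quaternary (C14H3 and ring O).
- C11 carries =C13H2, and C12 is the lactone C=O.

Assumption 1: the target SMILES is read as 5S,6R,7R,8R,10R, which places H6 and H7 cis on the lactone.
Assumption 2: 9 (stabilised) and 16 are taken as purchasable.

Step 1
Reactants: 1 (S)-lactic acid; 2 pivalaldehyde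
Product: 3 (2S,5S)-2-tert-butyl-5-methyl-1,3-dioxolan-4-one
Conditions: p-TsOH·H2O (cat.), H2SO4 (cat.), pentane, reflux, Dean–Stark; crystallisation from pentane/Et2O, −78 °C
Reagents that add atoms: none
Why: Acid-catalysed acetalisation with azeotropic removal of water should favour the cis-dioxolanone, in which the new acetal centre places tert-butyl on the face of the methyl group, and low-temperature crystallisation removes the trans isomer.

Step 2
Reactants: 3 (2S,5S)-2-tert-butyl-5-methyl-1,3-dioxolan-4-one; 4 allyl bromide
Product: 5 (2S,5R)-5-allyl-2-tert-butyl-5-methyl-1,3-dioxolan-4-one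
Conditions: LDA, THF, −78 °C; then 4, −78 → −30 °C
Reagents that add atoms: none
Why: Enolate alkylation under self-regeneration of the stereocentre: the planar lithium enolate is shielded on one face by the tert-butyl group, so allyl bromide enters trans to it and fixes quaternary C10 (R) with C9 and C8 attached.

Step 3
Reactants: 5 (2S,5R)-5-allyl-2-tert-butyl-5-methyl-1,3-dioxolan-4-one
Product: 6 (2R)-2-hydroxy-N-methoxy-N,2-dimethylpent-4-enamide
Conditions: MeNH(OMe)·HCl, i-PrMgCl, THF, −20 → 0 °C; aq. NH4Cl
Reagents that add atoms: N,O-dimethylhydroxylamine hydrochloride, CNOC.Cl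
Why: Weinreb amide formation by aminolysis of the acetal-lactone with the magnesium amide opens the ring, the hemiacetal alkoxide collapses with loss of pivalaldehyde, and C10 is not touched.

Step 4
Reactants: 6 (2R)-2-hydroxy-N-methoxy-N,2-dimethylpent-4-enamide; 7 ethynylmagnesium bromide
Product: 8 (4R)-4-hydroxy-4-methylhept-6-en-1-yn-3-one
Conditions: 7 (3 equiv), THF, 0 °C → rt; aq. NH4Cl
Reagents that add atoms: none
Why: Weinreb ketone synthesis: after deprotonation of the tertiary alcohol the alkynyl Grignard reagent adds once, the chelated tetrahedral adduct survives until the quench, and the terminal ynone (C1–C3) results without change at C10.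

Step 5
Reactants: 8 (4R)-4-hydroxy-4-methylhept-6-en-1-yn-3-one; 9 1,1-dibromoethene
Product: 10 (6R)-2-bromo-6-hydroxy-6-methylnona-1,8-dien-3-yn-5-one
Conditions: 9 (5 equiv), Pd(PPh3)4 (5 mol %), CuI (10 mol %), i-Pr2NEt, THF, rt
Reagents that add atoms: none
Why: Sonogashira coupling in which the excess of geminal dibromide and the non-nucleophilic base should hold the reaction at mono-alkynylation and spare the Michael-sensitive ynone, which installs C4 with its bromine and C15.

Step 6
Reactants: 10 (6R)-2-bromo-6-hydroxy-6-methylnona-1,8-dien-3-yn-5-one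
Product: 11 (2R)-2-allyl-5-(1-bromovinyl)-2-methylfuran-3(2H)-one
Conditions: (p-CF3C6H4)3PAuCl (5 mol %), AgOTf (5 mol %), toluene, rt
Reagents that add atoms: none
Why: Gold-catalysed 5-endo-dig cycloisomerisation of a γ-hydroxy alkynone: the cationic gold complex activates C2≡C3 for attack of the C10 hydroxyl at C3, and protodeauration gives the 3(2H)-furanone with C10 unchanged.

Step 7
Reactants: 11 (2R)-2-allyl-5-(1-bromovinyl)-2-methylfuran-3(2H)-one
Product: 13 2-[(2R)-5-(1-bromovinyl)-2-methyl-3-oxo-2,3-dihydrofuran-2-yl]acetaldehyde, via vicinal diol 12 (not isolated)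
Conditions: OsO4 (2 mol %), NaIO4, 2,6-lutidine, dioxane–H2O, rt
Reagents that add atoms: sodium periodate, [Na+].[O-]I(=O)(=O)=O; water, O
Why: Lemieux–Johnson cleavage: OsO4 should dihydroxylate only the isolated allyl double bond, because the bromodiene is deactivated by bromine and by conjugation with the furanone, and periodate cleaves the diol to the C8 aldehyde under lutidine buffering that suppresses β-elimination of the furanone oxygen.

Step 8
Reactants: 14 ethyl 2-[(trimethylsilyl)methyl]acrylate
Product: 15 2-[(trimethylsilyl)methyl]acrylic acid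
Conditions: LiOH·H2O, THF–H2O, rt; then 1 M HCl
Reagents that add atoms: lithium hydroxide, [Li+].[OH-]
Why: Saponification of the ethyl ester, to which the allylsilane is inert, followed by mild acidification.

Step 9
Reactants: 15 2-[(trimethylsilyl)methyl]acrylic acid; 16 (2R)-but-3-ene-1,2-diol
Product: 17 (2R)-2-hydroxybut-3-en-1-yl 2-[(trimethylsilyl)methyl]acrylate
Conditions: DCC, DMAP (cat.), CH2Cl2, −20 → 0 °C (16 in 1.5-fold excess)
Reagents that add atoms: none
Why: Steglich esterification at low temperature with the diol in excess should acylate the less hindered primary hydroxyl (O5), and the C6 stereocentre of the purchased diol is carried over unchanged.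

Step 10
Reactants: 17 (2R)-2-hydroxybut-3-en-1-yl 2-[(trimethylsilyl)methyl]acrylate
Product: 18 (2R)-2-[(tert-butyldimethylsilyl)oxy]but-3-en-1-yl 2-[(trimethylsilyl)methyl]acrylate
Conditions: TBSCl, imidazole, DMF, rt
Reagents that add atoms: tert-butyldimethylsilyl chloride, CC(C)(C)[Si](C)(C)Cl
Why: Standard silylation of the secondary allylic alcohol blocks O6 against premature ring contraction and provides the bulky group that later steers the attack at C7.

Step 11
Reactants: 18 (2R)-2-[(tert-butyldimethylsilyl)oxy]but-3-en-1-yl 2-[(trimethylsilyl)methyl]acrylate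
Product: 19 (5R)-5-[(tert-butyldimethylsilyl)oxy]-3-[(trimethylsilyl)methyl]-5,6-dihydro-2H-pyran-2-one
Conditions: second-generation Grubbs catalyst (H2IMes)(PCy3)Cl2Ru=CHPh (5 mol %), toluene (0.005 M), 80 °C
Reagents that add atoms: none
Why: Ring-closing metathesis of the monosubstituted alkene with the 1,1-disubstituted acrylate closes the temporary six-membered unsaturated lactone (C7=C11) with loss of ethene and leaves the allylsilane and C6 intact.

Step 12
Reactants: 13 2-[(2R)-5-(1-bromovinyl)-2-methyl-3-oxo-2,3-dihydrofuran-2-yl]acetaldehyde; 19 (5R)-5-[(tert-butyldimethylsilyl)oxy]-3-[(trimethylsilyl)methyl]-5,6-dihydro-2H-pyran-2-one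
Product: 20 (4R,5R)-4-{(1R)-2-[(2R)-5-(1-bromovinyl)-2-methyl-3-oxo-2,3-dihydrofuran-2-yl]-1-hydroxyethyl}-5-[(tert-butyldimethylsilyl)oxy]-3-methylidenetetrahydro-2H-pyran-2-one
Conditions: BF3·OEt2 (3 equiv), CH2Cl2, −78 → −40 °C; aq. NaHCO3
Reagents that add atoms: none
Why: Hosomi–Sakurai allylation of the BF3-activated aldehyde by the β-alkoxycarbonyl allylsilane (SE2′, loss of the silyl group unveils C11=C13): C7 is attacked trans to the neighbouring pseudoaxial silyloxy group of the half-chair (7R), and the open antiperiplanar transition state with H8 over the ring gives the syn C7/C8 relation (8R).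

Step 13
Reactants: 20 the C8 alcohol of step 12
Product: 21 (1R)-2-[(2R)-5-(1-bromovinyl)-2-methyl-3-oxo-2,3-dihydrofuran-2-yl]-1-{(4R,5R)-5-[(tert-butyldimethylsilyl)oxy]-3-methylidene-2-oxotetrahydro-2H-pyran-4-yl}ethyl 2-methylpropanoate
Conditions: (i-PrCO)2O, Et3N, DMAP (cat.), CH2Cl2, 0 °C → rt
Reagents that add atoms: isobutyric anhydride, CC(C)C(=O)OC(=O)C(C)C
Why: DMAP-catalysed acylation of the only free hydroxyl installs the isobutyrate at O8 with retention at C8.

Step 14
Reactants: 21 the silyl-protected pyranone isobutyrate of step 13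
Product: 23 (1R)-2-[(2R)-5-(1-bromovinyl)-2-methyl-3-oxo-2,3-dihydrofuran-2-yl]-1-[(2R,3R)-2-(hydroxymethyl)-4-methylidene-5-oxotetrahydrofuran-3-yl]ethyl 2-methylpropanoate, via hydroxy pyranone 22 (not isolated)
Conditions: 48 % aq. HF, MeCN, 0 °C → rt
Reagents that add atoms: none
Why: Acidic desilylation frees O6–H and acid-catalysed translactonisation moves the acyl group from primary O5 to O6 because the five-membered lactone is favoured over the six-membered one; no bond to C6 or C7 is broken, so the trans O6/C8 relation of the pyranone becomes the cis C5/C8 (H6/H7-cis) relation of the butyrolactone.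

Step 15
Reactants: 23 the hydroxymethyl butyrolactone of step 14
Product: 24 (1R)-2-[(2R)-5-(1-bromovinyl)-2-methyl-3-oxo-2,3-dihydrofuran-2-yl]-1-[(2R,3R)-2-formyl-4-methylidene-5-oxotetrahydrofuran-3-yl]ethyl 2-methylpropanoate
Conditions: Dess–Martin periodinane, CH2Cl2, 0 °C → rt; used without storage
Reagents that add atoms: none
Why: Dess–Martin oxidation converts the primary alcohol into the C5 aldehyde under non-basic conditions that should not enolise the epimerisable C6 position.

Step 16
Reactants: 24 the bromo aldehyde of step 15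
Product: 25 (5S,6R,7R,8R,10R)-5-hydroxy-1-oxo-3,10-epoxygermacra-2,4(15),11(13)-trien-12,6-olid-8-yl 2-methylpropanoate (CNP0384113.1)
Conditions: CrCl2 (15 equiv), NiCl2 (0.15 equiv), DMSO, rt, syringe-pump addition of 24 (final 0.002 M); aqueous work-up
Reagents that add atoms: none
Why: CrCl2 reduces NiCl2 to zerovalent nickel, which inserts into the activated C4–Br bond; transmetalation gives an alkenyl species of trivalent chromium that adds to the C5 aldehyde, and aqueous work-up frees the alcohol. The closest known reaction type is the Nozaki–Hiyama–Kishi macrocyclisation that is used for strained nine- and ten-membered rings. The nine-membered ring closes in the 9-exo-trig mode through C4–C5, chosen because its long forming distance best tolerates the span that the planar furanone imposes between C4 and C9. C5 is controlled by C6: with the C5=O dipole antiperiplanar to the poorly chelating C6–O lactone bond (Cornforth arrangement, same sense as the polar Felkin–Anh model) C4 arrives past H6, which should give the 5,6-anti product (5S). The step needs selectivity for the aldehyde over the C1 ketone, both esters and the α-methylene lactone, which the low basicity and high oxophilicity of alkenylchromium secure, and it needs closure to outrun dimerisation, which slow addition at high dilution secures. The neutral medium should keep C6 from epimerising and the β-acyloxy units from eliminating.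

Compound list
1 | (S)-lactic acid | C[C@H](O)C(=O)O | starting material
2 | pivalaldehyde | CC(C)(C)C=O | starting material
3 | (2S,5S)-2-tert-butyl-5-methyl-1,3-dioxolan-4-one | C[C@@H]1O[C@H](C(C)(C)C)OC1=O | intermediate
4 | allyl bromide | C=CCBr | starting material
5 | (2S,5R)-5-allyl-2-tert-butyl-5-methyl-1,3-dioxolan-4-one | C=CC[C@@]1(C)O[C@H](C(C)(C)C)OC1=O | intermediate
6 | (2R)-2-hydroxy-N-methoxy-N,2-dimethylpent-4-enamide | C=CC[C@@](C)(O)C(=O)N(C)OC | intermediate
7 | ethynylmagnesium bromide | C#C[Mg]Br | starting material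
8 | (4R)-4-hydroxy-4-methylhept-6-en-1-yn-3-one | C=CC[C@@](C)(O)C(=O)C#C | intermediate
9 | 1,1-dibromoethene | C=C(Br)Br | starting material
10 | (6R)-2-bromo-6-hydroxy-6-methylnona-1,8-dien-3-yn-5-one | C=CC[C@@](C)(O)C(=O)C#CC(Br)=C | intermediate
11 | (2R)-2-allyl-5-(1-bromovinyl)-2-methylfuran-3(2H)-one | C=CC[C@@]1(C)OC(=CC1=O)C(Br)=C | intermediate
12 | (2R)-5-(1-bromovinyl)-2-(2,3-dihydroxypropyl)-2-methylfuran-3(2H)-one (both carbinol epimers, not isolated) | OCC(O)C[C@@]1(C)OC(=CC1=O)C(Br)=C | intermediate
13 | 2-[(2R)-5-(1-bromovinyl)-2-methyl-3-oxo-2,3-dihydrofuran-2-yl]acetaldehyde | O=CC[C@@]1(C)OC(=CC1=O)C(Br)=C | intermediate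
14 | ethyl 2-[(trimethylsilyl)methyl]acrylate | CCOC(=O)C(=C)C[Si](C)(C)C | starting material
15 | 2-[(trimethylsilyl)methyl]acrylic acid | OC(=O)C(=C)C[Si](C)(C)C | intermediate
16 | (2R)-but-3-ene-1,2-diol | OC[C@H](O)C=C | starting material
17 | (2R)-2-hydroxybut-3-en-1-yl 2-[(trimethylsilyl)methyl]acrylate | C=C[C@@H](O)COC(=O)C(=C)C[Si](C)(C)C | intermediate
18 | (2R)-2-[(tert-butyldimethylsilyl)oxy]but-3-en-1-yl 2-[(trimethylsilyl)methyl]acrylate | C=C[C@@H](O[Si](C)(C)C(C)(C)C)COC(=O)C(=C)C[Si](C)(C)C | intermediate
19 | (5R)-5-[(tert-butyldimethylsilyl)oxy]-3-[(trimethylsilyl)methyl]-5,6-dihydro-2H-pyran-2-one | O=C1OC[C@H](O[Si](C)(C)C(C)(C)C)C=C1C[Si](C)(C)C | intermediate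
20 | methylidene pyranone with free C8 alcohol (6R,7R,8R,10R) | C=C1C(=O)OC[C@H](O[Si](C)(C)C(C)(C)C)[C@H]1[C@H](O)C[C@@]1(C)OC(=CC1=O)C(Br)=C | intermediate
21 | methylidene pyranone C8 isobutyrate (6R,7R,8R,10R) | C=C1C(=O)OC[C@H](O[Si](C)(C)C(C)(C)C)[C@H]1[C@H](OC(=O)C(C)C)C[C@@]1(C)OC(=CC1=O)C(Br)=C | intermediate
22 | 5-hydroxy methylidene pyranone C8 isobutyrate (6R,7S,8R,10R; same spatial arrangement, not isolated) | C=C1C(=O)OC[C@H](O)[C@H]1[C@H](OC(=O)C(C)C)C[C@@]1(C)OC(=CC1=O)C(Br)=C | intermediate
23 | cis-substituted α-methylene butyrolactone with C5 hydroxymethyl (6R,7R,8R,10R) | C=C1C(=O)O[C@@H](CO)[C@H]1[C@H](OC(=O)C(C)C)C[C@@]1(C)OC(=CC1=O)C(Br)=C | intermediate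
24 | cis-substituted α-methylene butyrolactone with C5 aldehyde (6R,7R,8R,10R) | C=C1C(=O)O[C@@H](C=O)[C@H]1[C@H](OC(=O)C(C)C)C[C@@]1(C)OC(=CC1=O)C(Br)=C | intermediate
25 | CNP0384113.1 (5S,6R,7R,8R,10R) | C=C1C(=O)O[C@@H]2[C@H]1[C@H](OC(=O)C(C)C)C[C@@]1(C)OC(=CC1=O)C(=C)[C@@H]2O | target

Total step count: 16. Longest linear sequence: 12 steps (steps 1–7 and 12–16); steps 8–11 form the second branch.

Steps most likely to fail

Step 16. Ring strain slows the closure, so intermolecular coupling may win. The alkenylnickel or alkenylchromium species may add to or reduce the α-methylene lactone, and the aldehyde may enolise at C6. The fallback runs the closure on a masked substrate instead of the unprotected one; it sets out from 23 and comes back at 25. Conjugate addition of thiophenol (Et3N cat., CH2Cl2) to C11=C13 gives the sulfide alcohol F1 (C11 epimers, of no consequence). Dess–Martin oxidation gives the sulfide aldehyde F2. The CrCl2/NiCl2 closure then gives the macrocyclic sulfide F3. NaIO4 in MeOH–H2O gives the macrocyclic sulfoxide F4. Thermolysis in toluene over CaCO3 restores the exocyclic methylene by syn elimination and gives 25.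

Step 12. The ester-conjugated allylsilane is a weak nucleophile, so Lewis-acid-induced β-elimination or decay of aldehyde 13 may outrun the addition, and the syn selectivity may erode. The fallback replaces the open-transition-state silane addition by a closed-transition-state allylchromium addition plus inversion; it sets out from 16 (with 13) and comes back at 21. Diol 16 is esterified with commercial 2-(bromomethyl)acrylic acid (DCC, DMAP) to the bromo ester F5. This is silylated (TBSCl, imidazole) to the silyl ether F6 and ring-closed with the same ruthenium catalyst to the bromomethyl pyranone F7. CrCl2 in THF couples F7 with 13, again trans to the silyloxy group but through a chair transition state, which should give the anti 8S alcohol F8. Mitsunobu esterification with isobutyric acid (PPh3, DIAD) inverts C8 and gives 21.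

Step 5. A second alkynylation of the product, dehydrobromination to a diyne, or amine- and copper-triggered Michael addition or premature cyclisation of the terminal ynone may consume the material. The fallback moves the palladium coupling to a robust alkyne and makes the ynone by acylation; it sets out from 6 and 9 and comes back at 10. Trimethylsilylacetylene is coupled with 9 (Pd(PPh3)4, CuI, i-Pr2NH) to the silyl bromoenyne F9. K2CO3 in MeOH gives 2-bromobut-1-en-3-yne F10, and EtMgBr in THF gives the alkynylmagnesium bromide F11. Addition of F11 (excess) to 6 gives 10.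

Further compounds
F1 | step 16 | sulfide alcohol (thiophenol adduct of 23, C11 epimers) | C(Sc1ccccc1)C2C(=O)O[C@@H](CO)[C@H]2[C@H](OC(=O)C(C)C)C[C@@]3(C)OC(=CC3=O)C(Br)=C
F2 | step 16 | sulfide aldehyde | C(Sc1ccccc1)C2C(=O)O[C@@H](C=O)[C@H]2[C@H](OC(=O)C(C)C)C[C@@]3(C)OC(=CC3=O)C(Br)=C
F3 | step 16 | macrocyclic sulfide | C(Sc1ccccc1)C2C(=O)O[C@@H]3[C@H]2[C@H](OC(=O)C(C)C)C[C@@]4(C)OC(=CC4=O)C(=C)[C@@H]3O
F4 | step 16 | macrocyclic sulfoxide | C(S(=O)c1ccccc1)C2C(=O)O[C@@H]3[C@H]2[C@H](OC(=O)C(C)C)C[C@@]4(C)OC(=CC4=O)C(=C)[C@@H]3O
F5 | step 12 | (2R)-2-hydroxybut-3-en-1-yl 2-(bromomethyl)acrylate | C=C[C@@H](O)COC(=O)C(=C)CBr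
F6 | step 12 | (2R)-2-[(tert-butyldimethylsilyl)oxy]but-3-en-1-yl 2-(bromomethyl)acrylate | C=C[C@@H](O[Si](C)(C)C(C)(C)C)COC(=O)C(=C)CBr
F7 | step 12 | (5R)-3-(bromomethyl)-5-[(tert-butyldimethylsilyl)oxy]-5,6-dihydro-2H-pyran-2-one | O=C1OC[C@H](O[Si](C)(C)C(C)(C)C)C=C1CBr
F8 | step 12 | C8 epimer of 20 (6R,7R,8S,10R) | C=C1C(=O)OC[C@H](O[Si](C)(C)C(C)(C)C)[C@H]1[C@@H](O)C[C@@]1(C)OC(=CC1=O)C(Br)=C
F9 | step 5 | (3-bromobut-3-en-1-yn-1-yl)trimethylsilane | C=C(Br)C#C[Si](C)(C)C
F10 | step 5 | 2-bromobut-1-en-3-yne | C=C(Br)C#C
F11 | step 5 | (3-bromobut-3-en-1-yn-1-yl)magnesium bromide | C=C(Br)C#C[Mg]Br
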